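Sequoiaflavone (7-O-methylamentoflavone): convergent route through a fluoride-displacement closure of ring C of unit 1

Everything rests on breaking the O1–C8a aryl ether bond of ring C in unit 1, the 7-methoxylated flavone. In one operation the key step closes that pyranone by intramolecular fluoride displacement, on a substrate that already holds the C3'–C8'' biaryl and the whole benzylated apigenin unit 2. Its precursor is a 1-(2,6-difluoro-4-methoxyphenyl)-3-aryl-1,3-diketone. The step exploits the symmetry of that future ring A: two equivalent fluorines flank the acyl-bearing carbon (later C4a), so either closure gives the same C8a–O1 bond, the C7 methyl ether is already in place, and the surviving fluorine at C5, peri to the C4 carbonyl, is a masked hydroxyl.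

Key step: step 8

Remark: iodine is introduced only after all three hydroxyls of apigenin are benzylated, because a 5,7-dialkoxyflavone should be iodinated at C8, whereas a free C5 hydroxyl would direct the electrophile to C6; the target has no stereocentre and its biaryl axis is not configurationally defined, so no stereocontrol is needed.

Step 1
Reactants: 1 apigenin
Product: 2 5,7,4'-tri-O-benzylapigenin
Conditions: BnBr (4.5 equiv), K2CO3, KI (cat.), DMF, 80 °C
Reagents that add atoms: benzyl bromide, BrCc1ccccc1
Why: Williamson etherification, in which the C7 and C4' phenoxides react readily and excess bromide with heating in DMF should also alkylate the hydrogen-bonded C5 hydroxyl, so that no free phenol is left to misdirect the iodination.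

Step 2
Reactants: 2 5,7,4'-tri-O-benzylapigenin
Product: 3 8-iodo-5,7,4'-tri-O-benzylapigenin
Conditions: NIS (1.05 equiv), TFA (cat.), MeCN–CH2Cl2, 0 °C → rt
Reagents that add atoms: N-iodosuccinimide, O=C1CCC(=O)N1I
Why: Electrophilic aromatic iodination, in which the doubly oxygen-activated ring A should react at C8 (flanked by the ring oxygen and one benzyloxy group) in preference to C6 (between two benzyloxy groups), while ring B and C3 are too electron-poor to compete.

Step 3
Reactants: 4 methyl 3-bromo-4-hydroxybenzoate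
Product: 5 methyl 4-(benzyloxy)-3-bromobenzoate
Conditions: BnBr, K2CO3, acetone, reflux
Reagents that add atoms: benzyl bromide, BrCc1ccccc1
Why: Williamson etherification of an acidic phenol under conditions that leave the methyl ester and the aryl bromide untouched.

Step 4
Reactants: 5 methyl 4-(benzyloxy)-3-bromobenzoate
Product: 6 methyl 4-(benzyloxy)-3-(4,4,5,5-tetramethyl-1,3,2-dioxaborolan-2-yl)benzoate
Conditions: B2pin2, Pd(dppf)Cl2 (cat.), KOAc, 1,4-dioxane, 90 °C
Reagents that add atoms: bis(pinacolato)diboron, CC1(C)OB(B2OC(C)(C)C(C)(C)O2)OC1(C)C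
Why: Miyaura borylation of the aryl bromide, with KOAc as a base too weak to promote biaryl homocoupling or ester cleavage.

Step 5
Reactants: 3 8-iodo-5,7,4'-tri-O-benzylapigenin; 6 methyl 4-(benzyloxy)-3-(4,4,5,5-tetramethyl-1,3,2-dioxaborolan-2-yl)benzoate
Product: 7 methyl 4-(benzyloxy)-3-{5,7-bis(benzyloxy)-2-[4-(benzyloxy)phenyl]-4-oxo-4H-chromen-8-yl}benzoate
Conditions: Pd(OAc)2 (5 mol %), SPhos (10 mol %), K3PO4, toluene–H2O (10:1), 90 °C
Reagents that add atoms: none
Why: Suzuki–Miyaura cross-coupling, for which the bulky electron-rich biarylphosphine SPhos is chosen because the new C3'–C8'' bond carries three ortho substituents, and the phosphate base in a biphasic medium spares the methyl ester.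

Step 6
Reactants: 8 3,5-difluoroanisole
Product: 11 1-(2,6-difluoro-4-methoxyphenyl)ethanone, via 2,6-difluoro-4-methoxyphenyllithium 9 (not isolated), via lithium hemiaminal adduct 10 (not isolated)
Conditions: n-BuLi, THF, −78 °C; MeC(O)N(OMe)Me, −78 → 0 °C; aq. HCl
Reagents that add atoms: N-methoxy-N-methylacetamide, CC(=O)N(C)OC
Why: Directed ortho-lithiation removes the most acidic ring proton, the one between the two fluorines, and the Weinreb ketone synthesis stops at the chelated tetrahedral adduct, so the ketone is released only on acidic work-up, while the low temperature prevents loss of LiF to an aryne.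

Step 7
Reactants: 11 1-(2,6-difluoro-4-methoxyphenyl)ethanone; 7 methyl 4-(benzyloxy)-3-{5,7-bis(benzyloxy)-2-[4-(benzyloxy)phenyl]-4-oxo-4H-chromen-8-yl}benzoate
Product: 13 1-(2,6-difluoro-4-methoxyphenyl)-3-{4-(benzyloxy)-3-[5,7-bis(benzyloxy)-2-(4-(benzyloxy)phenyl)-4-oxo-4H-chromen-8-yl]phenyl}propane-1,3-dione, via lithium 1-(2,6-difluoro-4-methoxyphenyl)ethenolate 12 (not isolated)
Conditions: 11 (2.5 equiv), LiHMDS (3.5 equiv), THF, −78 °C; then 7, −78 °C → rt; AcOH
Reagents that add atoms: none
Why: Crossed Claisen condensation, in which only the ketone can enolise and only the non-enolisable methyl benzoate 7 can act as acyl acceptor, and deprotonation of the product 1,3-diketone by the excess base pulls the equilibrium forward.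

Step 8
Reactants: 13 1-(2,6-difluoro-4-methoxyphenyl)-3-aryl-propane-1,3-dione carrying benzylated unit 2
Product: 14 8-{2-(benzyloxy)-5-(5-fluoro-7-methoxy-4-oxo-4H-chromen-2-yl)phenyl}-5,7-bis(benzyloxy)-2-[4-(benzyloxy)phenyl]-4H-chromen-4-one
Conditions: K2CO3 (3 equiv), dry DMF (0.05 M), 80 °C
Reagents that add atoms: none
Why: Carbonate deprotonates the diketone, and the enolate oxygen on the biaryl side adds to a fluorine-bearing carbon ortho to the aroyl group to give a Meisenheimer adduct whose charge is taken up by the C4 carbonyl and stabilised inductively by the second fluorine; loss of fluoride restores ring A and leaves the O1–C8a bond. The closest known reaction type is the intramolecular nucleophilic aromatic substitution (addition–elimination) that converts 2-fluoroaryl 1,3-diketones into chromones. Ring C closes in a formally 6-endo-trig mode, since the attacked C8a=C4a bond ends up inside the new six-membered ring, which is equivalent to an oxa-Michael addition to the aryl ketone followed by β-elimination. No stereocenter is created. The step needs oxygen rather than carbon attack, and the substrate secures this because attack by the central carbon or by the proximal oxygen would have to form a four-membered ring. Site selectivity is not an issue because the two fluorines are homotopic, and dilution keeps the still-activated C5 fluorine of the product from being displaced by a second enolate.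

Step 9
Reactants: 14 5-fluoro-7-methoxyflavone carrying benzylated unit 2
Product: 15 8-{2-(benzyloxy)-5-[5-(benzyloxy)-7-methoxy-4-oxo-4H-chromen-2-yl]phenyl}-5,7-bis(benzyloxy)-2-[4-(benzyloxy)phenyl]-4H-chromen-4-one
Conditions: BnOH (3 equiv), NaH (2.5 equiv), THF, 0 → 50 °C
Reagents that add atoms: benzyl alcohol, OCc1ccccc1
Why: Intermolecular nucleophilic aromatic substitution (addition–elimination), in which the C5 fluorine is ortho to the carbon bearing the C4 carbonyl, which accepts the charge of the adduct, so sodium benzyloxide should displace it while the aryl ethers are inert.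

Step 10
Reactants: 15 penta-O-benzylsequoiaflavone
Product: 16 sequoiaflavone
Conditions: H2 (1 atm), 10% Pd/C, THF–MeOH, rt
Reagents that add atoms: none
Why: Catalytic hydrogenolysis cleaves all five benzyl aryl ethers at once, while the C7 methyl ether and the C2=C3 bonds of both pyranones, which belong to conjugated 4-pyranone systems, should survive at ambient pressure.

Compound list

1 | apigenin (5,7-dihydroxy-2-(4-hydroxyphenyl)-4H-chromen-4-one) | O=c1cc(-c2ccc(O)cc2)oc2cc(O)cc(O)c12 | starting material
2 | 5,7,4'-tri-O-benzylapigenin (5,7-bis(benzyloxy)-2-[4-(benzyloxy)phenyl]-4H-chromen-4-one) | O=c1cc(-c2ccc(OCc3ccccc3)cc2)oc2cc(OCc3ccccc3)cc(OCc3ccccc3)c12 | intermediate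
3 | 8-iodo-5,7,4'-tri-O-benzylapigenin (5,7-bis(benzyloxy)-2-[4-(benzyloxy)phenyl]-8-iodo-4H-chromen-4-one) | O=c1cc(-c2ccc(OCc3ccccc3)cc2)oc2c(I)c(OCc3ccccc3)cc(OCc3ccccc3)c12 | intermediate
4 | methyl 3-bromo-4-hydroxybenzoate | COC(=O)c1ccc(O)c(Br)c1 | starting material
5 | methyl 4-(benzyloxy)-3-bromobenzoate | COC(=O)c1ccc(OCc2ccccc2)c(Br)c1 | intermediate
6 | methyl 4-(benzyloxy)-3-(4,4,5,5-tetramethyl-1,3,2-dioxaborolan-2-yl)benzoate | COC(=O)c1ccc(OCc2ccccc2)c(B2OC(C)(C)C(C)(C)O2)c1 | intermediate
7 | methyl 4-(benzyloxy)-3-{5,7-bis(benzyloxy)-2-[4-(benzyloxy)phenyl]-4-oxo-4H-chromen-8-yl}benzoate | COC(=O)c1ccc(OCc2ccccc2)c(-c2c(OCc3ccccc3)cc(OCc3ccccc3)c3c(=O)cc(-c4ccc(OCc5ccccc5)cc4)oc23)c1 | intermediate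
8 | 3,5-difluoroanisole | COc1cc(F)cc(F)c1 | starting material
9 | 2,6-difluoro-4-methoxyphenyllithium (not isolated) | [Li]c1c(F)cc(OC)cc1F | intermediate
10 | lithium 1-(2,6-difluoro-4-methoxyphenyl)-1-[methoxy(methyl)amino]ethan-1-olate, racemic (not isolated) | CC(O[Li])(N(C)OC)c1c(F)cc(OC)cc1F | intermediate
11 | 1-(2,6-difluoro-4-methoxyphenyl)ethanone | CC(=O)c1c(F)cc(OC)cc1F | intermediate
12 | lithium 1-(2,6-difluoro-4-methoxyphenyl)ethenolate (not isolated) | [Li]OC(=C)c1c(F)cc(OC)cc1F | intermediate
13 | 1-(2,6-difluoro-4-methoxyphenyl)-3-{4-(benzyloxy)-3-[5,7-bis(benzyloxy)-2-(4-(benzyloxy)phenyl)-4-oxo-4H-chromen-8-yl]phenyl}propane-1,3-dione (key-step precursor, largely enolised) | COc1cc(F)c(C(=O)CC(=O)c2ccc(OCc3ccccc3)c(-c3c(OCc4ccccc4)cc(OCc4ccccc4)c4c(=O)cc(-c5ccc(OCc6ccccc6)cc5)oc34)c2)c(F)c1 | intermediate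
14 | 8-{2-(benzyloxy)-5-(5-fluoro-7-methoxy-4-oxo-4H-chromen-2-yl)phenyl}-5,7-bis(benzyloxy)-2-[4-(benzyloxy)phenyl]-4H-chromen-4-one (key-step product) | COc1cc(F)c2c(=O)cc(-c3ccc(OCc4ccccc4)c(-c4c(OCc5ccccc5)cc(OCc5ccccc5)c5c(=O)cc(-c6ccc(OCc7ccccc7)cc6)oc45)c3)oc2c1 | intermediate
15 | 8-{2-(benzyloxy)-5-[5-(benzyloxy)-7-methoxy-4-oxo-4H-chromen-2-yl]phenyl}-5,7-bis(benzyloxy)-2-[4-(benzyloxy)phenyl]-4H-chromen-4-one (penta-O-benzylsequoiaflavone) | COc1cc(OCc2ccccc2)c2c(=O)cc(-c3ccc(OCc4ccccc4)c(-c4c(OCc5ccccc5)cc(OCc5ccccc5)c5c(=O)cc(-c6ccc(OCc7ccccc7)cc6)oc45)c3)oc2c1 | intermediate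
16 | sequoiaflavone (7-O-methylamentoflavone) | COc1cc(O)c2c(=O)cc(-c3ccc(O)c(-c4c(O)cc(O)c5c(=O)cc(-c6ccc(O)cc6)oc45)c3)oc2c1 | target

Total step count: 10. Longest linear sequence: 7 steps (steps 1, 2, 5, 7, 8, 9 and 10, from apigenin).

Steps most likely to fail

Step 8. The ring closure may be slow enough that the still-activated C5 fluorine of the product is displaced intermolecularly, by a second enolate or by dimethylamine released from the solvent, so that oligomers or an amino by-product form beside the flavone. The fallback sets out from ketone 11 and installs the C5 oxygen before the diketone is built. Benzyl alcohol and NaH (1 equiv, THF, 0 °C → rt) should replace one fluorine and give 1-[2-(benzyloxy)-6-fluoro-4-methoxyphenyl]ethanone F1. LiHMDS in THF converts it into lithium 1-[2-(benzyloxy)-6-fluoro-4-methoxyphenyl]ethenolate F2. Condensation with ester 7 as in step 7 should give 1-[2-(benzyloxy)-6-fluoro-4-methoxyphenyl]-3-aryl-propane-1,3-dione F3. Cs2CO3 in DMSO at 110 °C should then close ring C by expelling the only remaining fluorine, more slowly than in the difluoro series but without leaving an activated halide in the product. The fallback comes back to the route at compound 15, and step 9 is no longer needed.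

Step 7. Acyl transfer may stay incomplete because the para-alkoxybenzoate is a weak acceptor, and on prolonged warming the enolate may be consumed by self-condensation or by intermolecular attack on a fluorine. The fallback sets out from ester 7. Saponification (LiOH, THF–MeOH–H2O, rt, then acidification) should give 4-(benzyloxy)-3-{5,7-bis(benzyloxy)-2-[4-(benzyloxy)phenyl]-4-oxo-4H-chromen-8-yl}benzoic acid F4. Oxalyl chloride with catalytic DMF in CH2Cl2 converts it into the corresponding benzoyl chloride F5. This acylates ketone 11 under soft-enolisation conditions (MgBr2·OEt2, i-Pr2NEt, CH2Cl2, rt), a C-acylation that needs no strong base and no excess of a lithium enolate. The fallback comes back to the route at compound 13.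

Step 5. Transmetalation at the doubly ortho-substituted C8–palladium centre may be slow, so that reduction of the carbon–iodine bond and protodeboronation of the boronate outrun the coupling. The fallback sets out from iodide 3 and reverses the polarity of the partners. Miyaura borylation (B2pin2, Pd(dppf)Cl2, KOAc, DMSO, 80 °C) should give 5,7-bis(benzyloxy)-2-[4-(benzyloxy)phenyl]-8-(4,4,5,5-tetramethyl-1,3,2-dioxaborolan-2-yl)-4H-chromen-4-one F6. This is coupled with the unhindered bromide 5 (Pd(OAc)2, SPhos, K3PO4, toluene–H2O, 80 °C), so that oxidative addition takes place on the accessible partner. Step 4 is then omitted, and the fallback comes back to the route at compound 7.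

Further compounds

F1 | step 8 | 1-[2-(benzyloxy)-6-fluoro-4-methoxyphenyl]ethanone | CC(=O)c1c(F)cc(OC)cc1OCc1ccccc1
F2 | step 8 | lithium 1-[2-(benzyloxy)-6-fluoro-4-methoxyphenyl]ethenolate | [Li]OC(=C)c1c(F)cc(OC)cc1OCc1ccccc1
F3 | step 8 | 1-[2-(benzyloxy)-6-fluoro-4-methoxyphenyl]-3-{4-(benzyloxy)-3-[5,7-bis(benzyloxy)-2-(4-(benzyloxy)phenyl)-4-oxo-4H-chromen-8-yl]phenyl}propane-1,3-dione | COc1cc(F)c(C(=O)CC(=O)c2ccc(OCc3ccccc3)c(-c3c(OCc4ccccc4)cc(OCc4ccccc4)c4c(=O)cc(-c5ccc(OCc6ccccc6)cc5)oc34)c2)c(OCc2ccccc2)c1
F4 | step 7 | 4-(benzyloxy)-3-{5,7-bis(benzyloxy)-2-[4-(benzyloxy)phenyl]-4-oxo-4H-chromen-8-yl}benzoic acid | OC(=O)c1ccc(OCc2ccccc2)c(-c2c(OCc3ccccc3)cc(OCc3ccccc3)c3c(=O)cc(-c4ccc(OCc5ccccc5)cc4)oc23)c1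
F5 | step 7 | 4-(benzyloxy)-3-{5,7-bis(benzyloxy)-2-[4-(benzyloxy)phenyl]-4-oxo-4H-chromen-8-yl}benzoyl chloride | ClC(=O)c1ccc(OCc2ccccc2)c(-c2c(OCc3ccccc3)cc(OCc3ccccc3)c3c(=O)cc(-c4ccc(OCc5ccccc5)cc4)oc23)c1
F6 | step 5 | 5,7-bis(benzyloxy)-2-[4-(benzyloxy)phenyl]-8-(4,4,5,5-tetramethyl-1,3,2-dioxaborolan-2-yl)-4H-chromen-4-one | O=c1cc(-c2ccc(OCc3ccccc3)cc2)oc2c(B3OC(C)(C)C(C)(C)O3)c(OCc3ccccc3)cc(OCc3ccccc3)c12
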